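**Retrosynthetic overview**

1. The carbocycle, its C‑methyl stereocentre and the isopropylidene group are bought as (S)‑(−)‑pulegone 1, and the coumarin is bought intact. No ring of the target is built; the only ring closure is a temporary cyclic carbonate (step 4), opened again in step 5.
2. Quaternary carbon: its methyl and its CH2O carbon are both disconnected from the α′‑carbon of 1 (formylation to 2, C‑methylation to keto aldehyde 3, reduction to diol 4).
3. Key disconnection: the ring CH–CH2CH2CHO bond. It is cut into an electrophilic allylic carbon (the former ketone carbon, activated in cyclic carbonate 5) and a propanal homoenolate (d3 reagent, the cuprate from bromoacetal 6). An anti SN2‑type copper substitution joins them and sets the third stereocentre; half‑ester 7 then loses CO2 to free alcohol 8.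
4. Final disconnection: the aryl–O–CH2 ether between 8 and isofraxidin 9 (Mitsunobu), with the aldehyde released from acetal 10 in the same flask to give target 11.

Assumption: (S)‑(−)‑pulegone is bought as the single enantiomer (it is sold, at a higher price than its mirror image).

**Route**

Step 1
Reactants: 1 (S)‑(−)‑pulegone, (5S)‑5‑methyl‑2‑(propan‑2‑ylidene)cyclohexan‑1‑one
Product: 2 (2Z,3S)‑2‑(hydroxymethylidene)‑3‑methyl‑6‑(propan‑2‑ylidene)cyclohexan‑1‑one
Conditions: NaH, HCO2Et, THF, 0 → 25 °C; then 1 M HCl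
Reagents that add atoms: ethyl formate, CCOC=O
Why: crossed Claisen condensation (α′‑formylation), in which the only enolisable CH2 next to the ketone is formylated and the product is removed from the equilibrium as its chelated sodium enolate, so the enone and the existing methyl stereocentre are untouched.

Step 2
Reactants: 2 (2Z,3S)‑2‑(hydroxymethylidene)‑3‑methyl‑6‑(propan‑2‑ylidene)cyclohexan‑1‑one
Product: 3 (1R,6S)‑1,6‑dimethyl‑2‑oxo‑3‑(propan‑2‑ylidene)cyclohexane‑1‑carbaldehyde
Conditions: MeI, K2CO3, acetone, 56 °C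
Reagents that add atoms: iodomethane, CI
Why: C‑alkylation of a β‑keto aldehyde enolate, in which A(1,3) strain with the exocyclic enolate forces the neighbouring ring methyl axial, so MeI enters from the opposite face and the new quaternary centre carries its methyl trans and its formyl group cis to that ring methyl.

Step 3
Reactants: 3 (1R,6S)‑1,6‑dimethyl‑2‑oxo‑3‑(propan‑2‑ylidene)cyclohexane‑1‑carbaldehyde
Product: 4 (1R,2R,3S)‑2‑(hydroxymethyl)‑2,3‑dimethyl‑6‑(propan‑2‑ylidene)cyclohexan‑1‑ol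
Conditions: iBu2AlH (DIBAL‑H, 3.5 equiv), CH2Cl2, −78 → −20 °C; aq KNaC4H4O6 (potassium sodium tartrate) work‑up
Reagents that add atoms: none
Why: 1,2‑hydride reduction of both carbonyl groups, in which hydride adds axially to the ketone from the face opposite to the axial CH2O–Al group (the other face is also screened by the secondary methyl, and equatorial approach by the isopropylidene methyl), so the new carbinol oxygen is cis to CH2OH, as in the reduction of pulegone to cis‑pulegol.

Step 4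
Reactants: 4 (1R,2R,3S)‑2‑(hydroxymethyl)‑2,3‑dimethyl‑6‑(propan‑2‑ylidene)cyclohexan‑1‑ol
Product: 5 (4aR,5S,8aR)‑4a,5‑dimethyl‑8‑(propan‑2‑ylidene)‑4a,5,6,7,8,8a‑hexahydro‑4H‑1,3‑benzodioxin‑2‑one (cis‑fused cyclic carbonate)
Conditions: CDI, DMAP (cat.), toluene, 80 °C
Reagents that add atoms: 1,1′‑carbonyldiimidazole, O=C(n1ccnc1)n1ccnc1
Why: carbonylation of a 1,3‑diol, in which the primary alcohol is acylated first and the secondary allylic alcohol closes the six‑membered carbonate, which activates the allylic C–O bond and masks the primary alcohol in one operation without touching a stereocentre.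

Step 5
Reactants: 5 (4aR,5S,8aR)‑4a,5‑dimethyl‑8‑(propan‑2‑ylidene)‑4a,5,6,7,8,8a‑hexahydro‑4H‑1,3‑benzodioxin‑2‑one; 6 2‑(2‑bromoethyl)‑1,3‑dioxolane
Product: 8 {(1S,2S,6S)‑2‑[2‑(1,3‑dioxolan‑2‑yl)ethyl]‑1,6‑dimethyl‑3‑(propan‑2‑ylidene)cyclohexyl}methanol, via carbonate half‑ester 7 (not isolated)
Conditions: 6 (5 equiv), Mg, THF, 25 °C; CuBr·SMe2 (2.5 equiv), −40 °C; then 5, −40 → 0 °C; aq NH4Cl
Reagents that add atoms: none
Why: copper‑mediated allylic substitution in its anti SN2 mode with a propanal homoenolate equivalent (the d3 dialkylcuprate from the acetal Grignard reagent), in which the cuprate adds oxidatively anti to the allylic C–O bond, the allylcopper intermediate (trivalent copper) of a dialkylcuprate equilibrates and couples at the ring CH instead of the fully substituted isopropylidene carbon, and coupling with retention gives net inversion, so the chain ends trans to CH2O and to the secondary methyl and cis to the quaternary methyl, while half‑ester 7 loses CO2 on work‑up.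

Step 6
Reactants: 8 {(1S,2S,6S)‑2‑[2‑(1,3‑dioxolan‑2‑yl)ethyl]‑1,6‑dimethyl‑3‑(propan‑2‑ylidene)cyclohexyl}methanol; 9 isofraxidin, 7‑hydroxy‑6,8‑dimethoxy‑2H‑chromen‑2‑one
Product: 11 3‑[(1S,2S,3S)‑2‑{[(6,8‑dimethoxy‑2‑oxo‑2H‑chromen‑7‑yl)oxy]methyl}‑2,3‑dimethyl‑6‑(propan‑2‑ylidene)cyclohexyl]propanal, via dioxolane aryl ether 10 (not isolated)
Conditions: PPh3, DIAD, THF (2 M, ultrasound), 25 → 40 °C; then 2 M HCl, 25 °C
Reagents that add atoms: water, O
Why: Mitsunobu etherification followed by acetal hydrolysis, in which the acidic phenol displaces the neopentyl oxyphosphonium ion at the CH2 carbon (no stereocentre is involved, and high concentration with sonication offsets the steric hindrance) and dilute acid then cleaves only the dioxolane, leaving lactone, aryl ether and tetrasubstituted alkene intact.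

**Compound list**

1 | (S)‑(−)‑pulegone, (5S)‑5‑methyl‑2‑(propan‑2‑ylidene)cyclohexan‑1‑one | C[C@H]1CCC(=C(C)C)C(=O)C1 | starting material
2 | (2Z,3S)‑2‑(hydroxymethylidene)‑3‑methyl‑6‑(propan‑2‑ylidene)cyclohexan‑1‑one | C[C@H]1CCC(=C(C)C)C(=O)/C1=C\O | intermediate
3 | (1R,6S)‑1,6‑dimethyl‑2‑oxo‑3‑(propan‑2‑ylidene)cyclohexane‑1‑carbaldehyde | C[C@H]1CCC(=C(C)C)C(=O)[C@@]1(C)C=O | intermediate
4 | (1R,2R,3S)‑2‑(hydroxymethyl)‑2,3‑dimethyl‑6‑(propan‑2‑ylidene)cyclohexan‑1‑ol | C[C@H]1CCC(=C(C)C)[C@@H](O)[C@@]1(C)CO | intermediate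
5 | (4aR,5S,8aR)‑4a,5‑dimethyl‑8‑(propan‑2‑ylidene)‑4a,5,6,7,8,8a‑hexahydro‑4H‑1,3‑benzodioxin‑2‑one | C[C@H]1CCC(=C(C)C)[C@H]2OC(=O)OC[C@@]12C | intermediate
6 | 2‑(2‑bromoethyl)‑1,3‑dioxolane | BrCCC1OCCO1 | starting material
7 | {(1S,2S,6S)‑2‑[2‑(1,3‑dioxolan‑2‑yl)ethyl]‑1,6‑dimethyl‑3‑(propan‑2‑ylidene)cyclohexyl}methyl hydrogen carbonate (bromomagnesium salt in the flask) | C[C@H]1CCC(=C(C)C)[C@H](CCC2OCCO2)[C@@]1(C)COC(=O)O | intermediate (not isolated)
8 | {(1S,2S,6S)‑2‑[2‑(1,3‑dioxolan‑2‑yl)ethyl]‑1,6‑dimethyl‑3‑(propan‑2‑ylidene)cyclohexyl}methanol | C[C@H]1CCC(=C(C)C)[C@H](CCC2OCCO2)[C@@]1(C)CO | intermediate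
9 | isofraxidin, 7‑hydroxy‑6,8‑dimethoxy‑2H‑chromen‑2‑one | COc1cc2ccc(=O)oc2c(OC)c1O | starting material
10 | 7‑({(1S,2S,6S)‑2‑[2‑(1,3‑dioxolan‑2‑yl)ethyl]‑1,6‑dimethyl‑3‑(propan‑2‑ylidene)cyclohexyl}methoxy)‑6,8‑dimethoxy‑2H‑chromen‑2‑one | C[C@H]1CCC(=C(C)C)[C@H](CCC2OCCO2)[C@@]1(C)COc1c(OC)cc2ccc(=O)oc2c1OC | intermediate (not isolated)
11 | 3‑[(1S,2S,3S)‑2‑{[(6,8‑dimethoxy‑2‑oxo‑2H‑chromen‑7‑yl)oxy]methyl}‑2,3‑dimethyl‑6‑(propan‑2‑ylidene)cyclohexyl]propanal (CNP0213227.1) | COc1cc2ccc(=O)oc2c(OC)c1OC[C@@]1(C)[C@@H](C)CCC(=C(C)C)[C@@H]1CCC=O | target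

**Step count and risks**

Total steps: 6. Longest linear sequence: 6 (1 → 2 → 3 → 4 → 5 → 8 → 11).

Most likely to fail, in order:

Step 5. The cuprate may couple at the isopropylidene carbon instead (giving a quaternary carbon and an endocyclic alkene), eliminate to dienes, or react too slowly at the hindered allylic carbon. The fallback sets out from 5 and returns at 8. Carbonate 5 is treated with Pd(PPh3)4 and Et2Zn in THF in the presence of acrolein. This converts the allyl electrophile into an allylzinc nucleophile, which adds to the aldehyde C=O through its tertiary terminus and gives 4‑[(3S,4S)‑3‑(hydroxymethyl)‑3,4‑dimethylcyclohex‑1‑en‑1‑yl]‑4‑methylpent‑1‑en‑3‑ol F1 (both carbinol epimers, which converge). KH and 18‑crown‑6 in THF then trigger an anionic oxy‑Cope rearrangement of the dialkoxide; the oxyallyl unit acts as the homoenolate and forms the ring CH–CH2 bond from the face opposite to CH2O, while the isopropylidene group is regenerated. This gives 3‑[(1S,2S,3S)‑2‑(hydroxymethyl)‑2,3‑dimethyl‑6‑(propan‑2‑ylidene)cyclohexyl]propanal F2, and acetalisation with ethylene glycol and PPTS returns to 8.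

Step 6. The Mitsunobu reaction joins a neopentyl carbinol to a phenol with two ortho substituents. The fallback sets out from 8 and returns at 10. Alcohol 8 is converted with Tf2O and 2,6‑lutidine in CH2Cl2 at −78 °C into {(1S,2S,6S)‑2‑[2‑(1,3‑dioxolan‑2‑yl)ethyl]‑1,6‑dimethyl‑3‑(propan‑2‑ylidene)cyclohexyl}methyl trifluoromethanesulfonate F3. The caesium phenoxide of 9 (Cs2CO3, DMF, 25 → 60 °C) displaces the triflate to give 10, which is hydrolysed with 2 M HCl as in step 6.

Step 2. O‑methylation and base‑induced loss of the formyl group compete with C‑methylation at the hindered carbon. The fallback sets out from 1 and returns at 4. The kinetic α′‑enolate of 1 (LiN(iPr)2, THF, −78 °C) is trapped with monomeric formaldehyde to give (3S)‑2‑(hydroxymethyl)‑3‑methyl‑6‑(propan‑2‑ylidene)cyclohexan‑1‑one F4 (epimers at C2, which converge). Its alkoxide enolate (2.2 equiv LiN(iPr)2, −78 °C) is methylated with MeI anti to the ring methyl to give (2R,3S)‑2‑(hydroxymethyl)‑2,3‑dimethyl‑6‑(propan‑2‑ylidene)cyclohexan‑1‑one F5. Reduction with iBu2AlH as in step 3 gives 4.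

**Further compounds**

F1 | step 5 | 4‑[(3S,4S)‑3‑(hydroxymethyl)‑3,4‑dimethylcyclohex‑1‑en‑1‑yl]‑4‑methylpent‑1‑en‑3‑ol | C[C@H]1CCC(C(C)(C)C(O)C=C)=C[C@@]1(C)CO
F2 | step 5 | 3‑[(1S,2S,3S)‑2‑(hydroxymethyl)‑2,3‑dimethyl‑6‑(propan‑2‑ylidene)cyclohexyl]propanal | C[C@H]1CCC(=C(C)C)[C@H](CCC=O)[C@@]1(C)CO
F3 | step 6 | {(1S,2S,6S)‑2‑[2‑(1,3‑dioxolan‑2‑yl)ethyl]‑1,6‑dimethyl‑3‑(propan‑2‑ylidene)cyclohexyl}methyl trifluoromethanesulfonate | C[C@H]1CCC(=C(C)C)[C@H](CCC2OCCO2)[C@@]1(C)COS(=O)(=O)C(F)(F)F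
F4 | step 2 | (3S)‑2‑(hydroxymethyl)‑3‑methyl‑6‑(propan‑2‑ylidene)cyclohexan‑1‑one | C[C@H]1CCC(=C(C)C)C(=O)C1CO
F5 | step 2 | (2R,3S)‑2‑(hydroxymethyl)‑2,3‑dimethyl‑6‑(propan‑2‑ylidene)cyclohexan‑1‑one | C[C@H]1CCC(=C(C)C)C(=O)[C@@]1(C)CO
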